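**Retrosynthetic overview**

1. Target ⇐ fluoride unmasking of the silyl ether and silylethyl ester ⇐ C2–CH2 bond from a C2 dienyl triflate and the tin enolate of acetone; the C2=C3–C4=C4a diene is drawn regiospecifically from a C3-acetoxy C2-ketone with SmI2.
2. Key disconnection C8–C8a: amine-catalysed intramolecular Michael addition of a C7 ethyl ketone to a 6-acetoxy-6-methylcyclohexa-2,4-dienone, which closes ring B.
3. Enabling feature: ring A (C1, C2, C3, C4, C4a, C8a) is a 1,2-dihydrobenzene, so it maps onto an o-cresol ring that needs only a C–C bond at C8a and H at C1; C6 and C8 flank the C7 ketone of ring B and C1 flanks the transient C2 ketone, all three enolisable and equatorial, so only C8a needs absolute control.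
4. Dienone ⇐ Suzuki–Miyaura union (C1–C6') of a bromo quinol acetate with the side-chain alkenylboronate ⇐ Wessely oxidation of a bromophenol made from 4-hydroxy-3-methylbenzaldehyde and pentan-3-one; side chain: C4' by Sharpless epoxidation and aluminium-promoted 1,2-shift, C5'=C6' by carboalumination, C2'=C3' by Horner–Wadsworth–Emmons.
5. Ring order: ring A is present from the start as the benzene ring (dearomatised in step 11); ring B is the only ring built and is closed last, in step 13.

Key step: step 13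

Numbering: the core is numbered as a 1,5,6,7,8,8a-hexahydronaphthalene (C1 bears the side chain, C2 the 2-oxopropyl group, C3 a methyl, C7 is the ketone, C6 and C8 bear methyls; ring B = C4a, C5, C6, C7, C8, C8a); side-chain atoms are primed, C1' = CO2H to C6' on C1.

Assumption: the target's configurations at C6 and C8 (both α to the C7 ketone), and at C1 while C2 is still a ketone, are taken to be the thermodynamically preferred ones, so they are set by equilibration.

**Route**

Step 1
Reactants: 1 diethylphosphonoacetic acid; 2 2-(trimethylsilyl)ethanol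
Product: 3 2-(trimethylsilyl)ethyl 2-(diethoxyphosphoryl)acetate
Conditions: DCC, DMAP (cat.), CH2Cl2, 0 °C → rt
Reagents that add atoms: none
Why: Steglich esterification of an unhindered acid with a primary alcohol is routine and gives the fluoride-labile ester that later lets acid and alcohol be unmasked together; no stereocentre is formed.

Step 2
Reactants: 4 (2E)-3-methylpent-2-en-4-yn-1-ol
Product: 6 (2E,4E)-5-iodo-3,4-dimethylpenta-2,4-dien-1-ol, via dienylalane 5 (not isolated)
Conditions: AlMe3 (3 equiv), Cp2ZrCl2 (25 mol %), CH2Cl2, 0 °C → rt; then I2, THF, −30 → 0 °C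
Reagents that add atoms: trimethylaluminium C[Al](C)C; iodine II
Why: Zirconium-catalysed carboalumination (Negishi) adds methyl and AlMe2 syn across the terminal alkyne with methyl on the internal carbon, and iodinolysis of the C–Al bond goes with retention, so the new trisubstituted alkene should be E while the existing E-alkene and the alcohol (as R–O–AlMe2) are untouched.

Step 3
Reactants: 6 (2E,4E)-5-iodo-3,4-dimethylpenta-2,4-dien-1-ol
Product: 7 [(2S,3S)-3-[(1E)-1-iodoprop-1-en-2-yl]-3-methyloxiran-2-yl]methanol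
Conditions: Ti(OiPr)4 (10 mol %), L-(+)-diethyl tartrate (12 mol %), t-BuOOH, 4 Å MS, CH2Cl2, −20 °C
Reagents that add atoms: tert-butyl hydroperoxide CC(C)(C)OO
Why: Sharpless asymmetric epoxidation oxidises only the allylic-alcohol alkene, and the Ti(OiPr)4/L-(+)-tartrate catalyst delivers oxygen to the face that gives the (2S,3S)-epoxide of an E-configured 3,3-disubstituted allylic alcohol, which fixes the oxirane carbon that becomes C4'.

Step 4
Reactants: 7 [(2S,3S)-3-[(1E)-1-iodoprop-1-en-2-yl]-3-methyloxiran-2-yl]methanol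
Product: 8 tert-butyl{[(2S,3S)-3-[(1E)-1-iodoprop-1-en-2-yl]-3-methyloxiran-2-yl]methoxy}dimethylsilane
Conditions: TBSCl, imidazole, CH2Cl2, 0 °C → rt
Reagents that add atoms: tert-butyldimethylsilyl chloride CC(C)(C)[Si](C)(C)Cl
Why: Standard silylation of the primary alcohol installs the siloxymethyl group that migrates in the next step and then serves as the protecting group of the C4' hydroxymethyl; no stereocentre changes.

Step 5
Reactants: 8 tert-butyl{[(2S,3S)-3-[(1E)-1-iodoprop-1-en-2-yl]-3-methyloxiran-2-yl]methoxy}dimethylsilane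
Product: 9 (2S,3E)-2-{[tert-butyl(dimethyl)silyl]oxymethyl}-4-iodo-2,3-dimethylbut-3-enal
Conditions: MeAl(OAr)2 (MABR, Ar = 4-bromo-2,6-di-tert-butylphenyl, 2 equiv), CH2Cl2, −78 °C
Reagents that add atoms: none
Why: Lewis-acid-promoted epoxy silyl ether rearrangement (semipinacol-type 1,2-shift): the bulky MeAl(OAr)2 opens the oxirane at the tertiary allylic carbon and the siloxymethyl group migrates anti to the breaking C–O bond, so the quaternary centre should form with inversion and full transfer of the epoxide configuration, giving (S).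

Step 6
Reactants: 9 (2S,3E)-2-{[tert-butyl(dimethyl)silyl]oxymethyl}-4-iodo-2,3-dimethylbut-3-enal; 3 2-(trimethylsilyl)ethyl 2-(diethoxyphosphoryl)acetate
Product: 10 2-(trimethylsilyl)ethyl (2E,4S,5E)-4-{[tert-butyl(dimethyl)silyl]oxymethyl}-6-iodo-4,5-dimethylhexa-2,5-dienoate
Conditions: NaH, THF, 0 °C → rt
Reagents that add atoms: none
Why: Horner–Wadsworth–Emmons olefination of a non-enolisable aldehyde with a stabilised phosphonate should give the E-enoate, and the quaternary centre cannot epimerise.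

Step 7
Reactants: 10 2-(trimethylsilyl)ethyl (2E,4S,5E)-4-{[tert-butyl(dimethyl)silyl]oxymethyl}-6-iodo-4,5-dimethylhexa-2,5-dienoate
Product: 11 2-(trimethylsilyl)ethyl (2E,4S,5E)-4-{[tert-butyl(dimethyl)silyl]oxymethyl}-4,5-dimethyl-6-(4,4,5,5-tetramethyl-1,3,2-dioxaborolan-2-yl)hexa-2,5-dienoate
Conditions: B2pin2, PdCl2(PPh3)2 (3 mol %), PPh3, KOPh, toluene, 50 °C
Reagents that add atoms: bis(pinacolato)diboron CC1(C)OB(OC1(C)C)B1OC(C)(C)C(C)(C)O1
Why: Miyaura borylation of an alkenyl iodide with a phenoxide base proceeds with retention of alkene geometry and tolerates the enoate and both silyl groups.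

Step 8
Reactants: 12 4-hydroxy-3-methylbenzaldehyde; 13 pentan-3-one
Product: 14 (1E)-1-(4-hydroxy-3-methylphenyl)-2-methylpent-1-en-3-one
Conditions: 13 (5 equiv), HCl (g), 0 °C → rt
Reagents that add atoms: none
Why: Acid-mediated crossed aldol condensation of a non-enolisable aromatic aldehyde with a symmetrical ketone gives the conjugated E-enone and brings in C5 to C8 with both ring-B methyl groups in one step.

Step 9
Reactants: 14 (1E)-1-(4-hydroxy-3-methylphenyl)-2-methylpent-1-en-3-one
Product: 15 rac-1-(4-hydroxy-3-methylphenyl)-2-methylpentan-3-one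
Conditions: H2 (1 atm), Pd/C, EtOAc, rt
Reagents that add atoms: none
Why: Catalytic hydrogenation saturates the conjugated C=C in preference to the ketone and the arene; the new centre (future C6) is racemic, which does not matter because it is equilibrated in step 13.

Step 10
Reactants: 15 rac-1-(4-hydroxy-3-methylphenyl)-2-methylpentan-3-one
Product: 16 rac-1-(3-bromo-4-hydroxy-5-methylphenyl)-2-methylpentan-3-one
Conditions: NBS, MeCN, 0 °C
Reagents that add atoms: N-bromosuccinimide O=C1CCC(=O)N1Br
Why: Electrophilic aromatic bromination goes to the only free position ortho to the hydroxyl group (future C1), which blocks that site in the next step and provides the handle for the side chain.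

Step 11
Reactants: 16 rac-1-(3-bromo-4-hydroxy-5-methylphenyl)-2-methylpentan-3-one
Product: 17 5-bromo-1-methyl-3-(2-methyl-3-oxopentyl)-6-oxocyclohexa-2,4-dien-1-yl acetate
Conditions: Pb(OAc)4, AcOH, rt
Reagents that add atoms: lead tetraacetate CC(=O)O[Pb](OC(C)=O)(OC(C)=O)OC(C)=O
Why: Wessely oxidation transfers acetate from an ArO–Pb(OAc)3 intermediate to an ortho carbon, and with the other ortho position carrying bromine the methyl-bearing carbon (future C3) should be acetoxylated to give the cyclohexa-2,4-dienone; the new quaternary centre is racemic and is erased in step 14.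

Step 12
Reactants: 17 5-bromo-1-methyl-3-(2-methyl-3-oxopentyl)-6-oxocyclohexa-2,4-dien-1-yl acetate; 11 2-(trimethylsilyl)ethyl (2E,4S,5E)-4-{[tert-butyl(dimethyl)silyl]oxymethyl}-4,5-dimethyl-6-(4,4,5,5-tetramethyl-1,3,2-dioxaborolan-2-yl)hexa-2,5-dienoate
Product: 18 2-(trimethylsilyl)ethyl (2E,4S,5E)-6-[5-acetoxy-5-methyl-3-(2-methyl-3-oxopentyl)-6-oxocyclohexa-1,3-dien-1-yl]-4-{[tert-butyl(dimethyl)silyl]oxymethyl}-4,5-dimethylhexa-2,5-dienoate
Conditions: Pd(OAc)2 (5 mol %), SPhos (10 mol %), K3PO4, THF/H2O, rt → 40 °C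
Reagents that add atoms: none
Why: Suzuki–Miyaura coupling at the activated α-bromo enone carbon forms the C1–C6' bond with retention of the E geometry under mild phosphate conditions that should leave the tertiary acetate in place.

Step 13
Reactants: 18 2-(trimethylsilyl)ethyl (2E,4S,5E)-6-[5-acetoxy-5-methyl-3-(2-methyl-3-oxopentyl)-6-oxocyclohexa-1,3-dien-1-yl]-4-{[tert-butyl(dimethyl)silyl]oxymethyl}-4,5-dimethylhexa-2,5-dienoate
Product: 20 2-(trimethylsilyl)ethyl (2E,4S,5E)-6-[(1S,6S,8R,8aS)-3-acetoxy-3,6,8-trimethyl-2,7-dioxo-1,2,3,5,6,7,8,8a-octahydronaphthalen-1-yl]-4-{[tert-butyl(dimethyl)silyl]oxymethyl}-4,5-dimethylhexa-2,5-dienoate, via kinetic Michael adduct 19 (not isolated)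
Conditions: 9-amino-9-deoxy-epi-quinine or 9-amino-9-deoxy-epi-quinidine (20 mol %, the pseudo-enantiomer that gives (8aS)-19), 2-FC6H4CO2H (40 mol %), toluene, 40 °C; then DBU (20 mol %), 0 °C → rt
Reagents that add atoms: none
Why: Proposed new method: the cinchona primary amine condenses with the C7 ethyl ketone to its less substituted enamine, whose carbon C8 adds to C8a, the β-carbon of the alkenyl-substituted dienone arm, and hydrolysis of the resulting iminium frees the catalyst (intramolecular enamine Michael addition). The closest known reaction types are the amine-catalysed intramolecular Michael addition of tethered carbonyl donors to dearomatised cyclohexadienones and the primary-amine-catalysed addition of ketones to enones; new here are the linear 2,4-dienone (quinol acetate) acceptor and catalyst control over a substrate that already carries remote stereocentres. Ring B (C4a, C5, C6, C7, C8, C8a) is the only ring closed, through the C8–C8a bond in the 6-exo-trig mode with the enamine double bond inside the forming ring. C8a is set by the catalyst, whose protonated quinuclidine should hold the dienone carbonyl by hydrogen bonding so that the enamine reaches one face of C8a only, the distant C3, C6 and C4' centres not being expected to interfere. C8 and C6 (α to the C7 ketone) and C1 (α to the C2 ketone) are then settled by DBU equilibration to the all-equatorial ring B and to the C1 side chain trans to C8, all relayed from C8a. The step needs 1,4- over 1,6-addition and no loss of acetic acid: attack at C4 would be 6-endo at a carbon next to the quaternary C3, and the acetate has no acidic hydrogen placed for elimination.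

Step 14
Reactants: 20 2-(trimethylsilyl)ethyl (2E,4S,5E)-6-[(1S,6S,8R,8aS)-3-acetoxy-3,6,8-trimethyl-2,7-dioxo-1,2,3,5,6,7,8,8a-octahydronaphthalen-1-yl]-4-{[tert-butyl(dimethyl)silyl]oxymethyl}-4,5-dimethylhexa-2,5-dienoate
Product: 22 2-(trimethylsilyl)ethyl (2E,4S,5E)-4-{[tert-butyl(dimethyl)silyl]oxymethyl}-4,5-dimethyl-6-[(1S,6S,8R,8aR)-3,6,8-trimethyl-7-oxo-2-(trifluoromethanesulfonyloxy)-1,5,6,7,8,8a-hexahydronaphthalen-1-yl]hexa-2,5-dienoate, via samarium dienolate 21 (not isolated)
Conditions: SmI2 (2.5 equiv), THF, −78 °C; then N-(5-chloropyridin-2-yl)triflimide, −78 → 0 °C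
Reagents that add atoms: N-(5-chloropyridin-2-yl)bis(trifluoromethanesulfonyl)imide O=S(=O)(N(c1ccc(Cl)cn1)S(=O)(=O)C(F)(F)F)C(F)(F)F
Why: SmI2 cleaves the α-acyloxy ketone reductively by two single-electron transfers to give the C2–O–SmI2 dienolate regiospecifically and without base (so C1 is untouched), and O-sulfonylation by the triflimide should fix the C2=C3–C4=C4a diene; both C3 epimers converge to one compound.

Step 15
Reactants: 22 2-(trimethylsilyl)ethyl (2E,4S,5E)-4-{[tert-butyl(dimethyl)silyl]oxymethyl}-4,5-dimethyl-6-[(1S,6S,8R,8aR)-3,6,8-trimethyl-7-oxo-2-(trifluoromethanesulfonyloxy)-1,5,6,7,8,8a-hexahydronaphthalen-1-yl]hexa-2,5-dienoate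
Product: 23 2-(trimethylsilyl)ethyl (2E,4S,5E)-4-{[tert-butyl(dimethyl)silyl]oxymethyl}-4,5-dimethyl-6-[(1S,6S,8R,8aR)-3,6,8-trimethyl-7-oxo-2-(2-oxopropyl)-1,5,6,7,8,8a-hexahydronaphthalen-1-yl]hexa-2,5-dienoate
Conditions: Bu3SnOMe, isopropenyl acetate, PdCl2[P(o-tol)3]2 (5 mol %), LiCl, toluene, 80 °C
Reagents that add atoms: isopropenyl acetate CC(=C)OC(C)=O
Why: Palladium-catalysed cross-coupling of the dienyl triflate with Bu3SnCH2C(O)CH3, generated in the flask from Bu3SnOMe and isopropenyl acetate, forms the C2–CH2 bond under neutral conditions that should keep the β,γ-unsaturated methyl ketone out of conjugation.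

Step 16
Reactants: 23 2-(trimethylsilyl)ethyl (2E,4S,5E)-4-{[tert-butyl(dimethyl)silyl]oxymethyl}-4,5-dimethyl-6-[(1S,6S,8R,8aR)-3,6,8-trimethyl-7-oxo-2-(2-oxopropyl)-1,5,6,7,8,8a-hexahydronaphthalen-1-yl]hexa-2,5-dienoate
Product: 24 (2E,4S,5E)-4-(hydroxymethyl)-4,5-dimethyl-6-[(1S,6S,8R,8aR)-3,6,8-trimethyl-7-oxo-2-(2-oxopropyl)-1,5,6,7,8,8a-hexahydronaphthalen-1-yl]hexa-2,5-dienoic acid
Conditions: TBAF, AcOH, THF, 0 °C → rt
Reagents that add atoms: none
Why: Fluoride cleaves the primary silyl ether and, by β-elimination, the 2-(trimethylsilyl)ethyl ester in one operation, and the acetic acid buffer should prevent base-induced migration of the diene or epimerisation.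

**Compound list**

1 | diethylphosphonoacetic acid | OC(=O)CP(=O)(OCC)OCC | starting material
2 | 2-(trimethylsilyl)ethanol | C[Si](C)(C)CCO | starting material
3 | 2-(trimethylsilyl)ethyl 2-(diethoxyphosphoryl)acetate | CCOP(=O)(OCC)CC(=O)OCC[Si](C)(C)C | intermediate
4 | (2E)-3-methylpent-2-en-4-yn-1-ol | C#C/C(C)=C/CO | starting material
5 | [(1E,3E)-5-(dimethylalumanyloxy)-2,3-dimethylpenta-1,3-dien-1-yl]dimethylalumane | C[Al](C)OC/C=C(\C)/C(C)=C/[Al](C)C | intermediate (not isolated)
6 | (2E,4E)-5-iodo-3,4-dimethylpenta-2,4-dien-1-ol | OC/C=C(\C)/C(C)=C/I | intermediate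
7 | [(2S,3S)-3-[(1E)-1-iodoprop-1-en-2-yl]-3-methyloxiran-2-yl]methanol | OC[C@@H]1O[C@@]1(C)/C(C)=C/I | intermediate
8 | tert-butyl{[(2S,3S)-3-[(1E)-1-iodoprop-1-en-2-yl]-3-methyloxiran-2-yl]methoxy}dimethylsilane | CC(C)(C)[Si](C)(C)OC[C@@H]1O[C@@]1(C)/C(C)=C/I | intermediate
9 | (2S,3E)-2-{[tert-butyl(dimethyl)silyl]oxymethyl}-4-iodo-2,3-dimethylbut-3-enal | O=C[C@@](CO[Si](C)(C)C(C)(C)C)(C)/C(C)=C/I | intermediate
10 | 2-(trimethylsilyl)ethyl (2E,4S,5E)-4-{[tert-butyl(dimethyl)silyl]oxymethyl}-6-iodo-4,5-dimethylhexa-2,5-dienoate | C[Si](C)(C)CCOC(=O)/C=C/[C@@](CO[Si](C)(C)C(C)(C)C)(C)/C(C)=C/I | intermediate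
11 | 2-(trimethylsilyl)ethyl (2E,4S,5E)-4-{[tert-butyl(dimethyl)silyl]oxymethyl}-4,5-dimethyl-6-(4,4,5,5-tetramethyl-1,3,2-dioxaborolan-2-yl)hexa-2,5-dienoate | C[Si](C)(C)CCOC(=O)/C=C/[C@@](CO[Si](C)(C)C(C)(C)C)(C)/C(C)=C/B1OC(C)(C)C(C)(C)O1 | intermediate
12 | 4-hydroxy-3-methylbenzaldehyde | Cc1cc(C=O)ccc1O | starting material
13 | pentan-3-one | CCC(=O)CC | starting material
14 | (1E)-1-(4-hydroxy-3-methylphenyl)-2-methylpent-1-en-3-one | CCC(=O)/C(C)=C/c1ccc(O)c(C)c1 | intermediate
15 | rac-1-(4-hydroxy-3-methylphenyl)-2-methylpentan-3-one | CCC(=O)C(C)Cc1ccc(O)c(C)c1 | intermediate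
16 | rac-1-(3-bromo-4-hydroxy-5-methylphenyl)-2-methylpentan-3-one | CCC(=O)C(C)Cc1cc(C)c(O)c(Br)c1 | intermediate
17 | 5-bromo-1-methyl-3-(2-methyl-3-oxopentyl)-6-oxocyclohexa-2,4-dien-1-yl acetate (racemic, both diastereomers) | CCC(=O)C(C)CC1=CC(C)(OC(C)=O)C(=O)C(Br)=C1 | intermediate
18 | 2-(trimethylsilyl)ethyl (2E,4S,5E)-6-[5-acetoxy-5-methyl-3-(2-methyl-3-oxopentyl)-6-oxocyclohexa-1,3-dien-1-yl]-4-{[tert-butyl(dimethyl)silyl]oxymethyl}-4,5-dimethylhexa-2,5-dienoate (epimers at the acetoxy carbon and at C2 of the oxopentyl chain) | CCC(=O)C(C)CC1=CC(C)(OC(C)=O)C(=O)C(/C=C(\C)[C@](C)(/C=C/C(=O)OCC[Si](C)(C)C)CO[Si](C)(C)C(C)(C)C)=C1 | intermediate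
19 | kinetic Michael adduct: the octahydronaphthalene-2,7-dione of 20 with only C8a (S) and C4' (S) defined, epimeric at C1, C3, C6 and C8 | O=C1C(C)(OC(C)=O)C=C2CC(C)C(=O)C(C)[C@H]2C1/C=C(\C)[C@](C)(/C=C/C(=O)OCC[Si](C)(C)C)CO[Si](C)(C)C(C)(C)C | intermediate (not isolated)
20 | 2-(trimethylsilyl)ethyl (2E,4S,5E)-6-[(1S,6S,8R,8aS)-3-acetoxy-3,6,8-trimethyl-2,7-dioxo-1,2,3,5,6,7,8,8a-octahydronaphthalen-1-yl]-4-{[tert-butyl(dimethyl)silyl]oxymethyl}-4,5-dimethylhexa-2,5-dienoate (both C3 epimers; C1, C6, C8, C8a arranged as in the target) | O=C1C(C)(OC(C)=O)C=C2C[C@H](C)C(=O)[C@H](C)[C@H]2[C@@H]1/C=C(\C)[C@](C)(/C=C/C(=O)OCC[Si](C)(C)C)CO[Si](C)(C)C(C)(C)C | intermediate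
21 | C2–O–SmI2 dienolate of 20 after loss of acetate (C2=C3 and C4=C4a; 1S,6S,8R,8aR) | I[Sm](I)OC1=C(C)C=C2C[C@H](C)C(=O)[C@H](C)[C@H]2[C@@H]1/C=C(\C)[C@](C)(/C=C/C(=O)OCC[Si](C)(C)C)CO[Si](C)(C)C(C)(C)C | intermediate (not isolated)
22 | 2-(trimethylsilyl)ethyl (2E,4S,5E)-4-{[tert-butyl(dimethyl)silyl]oxymethyl}-4,5-dimethyl-6-[(1S,6S,8R,8aR)-3,6,8-trimethyl-7-oxo-2-(trifluoromethanesulfonyloxy)-1,5,6,7,8,8a-hexahydronaphthalen-1-yl]hexa-2,5-dienoate | FC(F)(F)S(=O)(=O)OC1=C(C)C=C2C[C@H](C)C(=O)[C@H](C)[C@H]2[C@@H]1/C=C(\C)[C@](C)(/C=C/C(=O)OCC[Si](C)(C)C)CO[Si](C)(C)C(C)(C)C | intermediate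
23 | 2-(trimethylsilyl)ethyl (2E,4S,5E)-4-{[tert-butyl(dimethyl)silyl]oxymethyl}-4,5-dimethyl-6-[(1S,6S,8R,8aR)-3,6,8-trimethyl-7-oxo-2-(2-oxopropyl)-1,5,6,7,8,8a-hexahydronaphthalen-1-yl]hexa-2,5-dienoate | CC(=O)CC1=C(C)C=C2C[C@H](C)C(=O)[C@H](C)[C@H]2[C@@H]1/C=C(\C)[C@](C)(/C=C/C(=O)OCC[Si](C)(C)C)CO[Si](C)(C)C(C)(C)C | intermediate
24 | (2E,4S,5E)-4-(hydroxymethyl)-4,5-dimethyl-6-[(1S,6S,8R,8aR)-3,6,8-trimethyl-7-oxo-2-(2-oxopropyl)-1,5,6,7,8,8a-hexahydronaphthalen-1-yl]hexa-2,5-dienoic acid | CC(=O)CC1=C(C)C=C2C[C@H](C)C(=O)[C@H](C)[C@H]2[C@@H]1/C=C(\C)[C@](C)(/C=C/C(=O)O)CO | target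

**Count and risks**

Total step count: 16. Longest linear sequence: 11 steps (steps 2 to 7, then 12 to 16).

Step 13 (proposed new method) is the most likely to fail. Facial control at C8a may be poor if uncatalysed cyclisation competes or if the catalyst is mismatched with the distant centres. Enamine formation at the branched ketone may be slow, and 1,6-addition at C4 may compete. The fallback uses known chemistry and sets out from 18. A base-mediated intramolecular Michael addition of the ketone to the dienone (Cs2CO3 or DBU, MeCN, rt), without facial control and followed by the same equilibration, should give 20 together with its ring-antipodal diastereomer, the (1R,6R,8S,8aR)-acetoxy diketone F1. The two differ as diastereomers because C4' is fixed, so they should be separable by chromatography. F1 would be returned to the equilibrium by retro-Michael and Michael addition under DBU at 60 °C and recycled; the route is rejoined at 20.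

Step 14 may fail through incomplete O-sulfonylation of the oxophilic trivalent samarium dienolate, with C-protonation on work-up, or through over-reduction of the enoate. The fallback sets out from 20 and separates the two events. SmI2 with MeOH at −78 °C should give the deacetoxylated β,γ-unsaturated ketone F2. Kinetic deprotonation with KHMDS at −78 °C, where the C3 hydrogen is the less hindered, doubly activated α-hydrogen, and trapping with the same triflimide then returns to the route at 22.

Step 12 may fail through ionisation of the tertiary allylic acetate by zerovalent palladium with reductive re-aromatisation, or through base-induced loss of the acetate. The fallback reverses the order and sets out from 16. Suzuki–Miyaura coupling of the bromophenol with 11 (Pd(OAc)2, SPhos, K3PO4) should give the alkenylphenol F3. Wessely oxidation of F3 with Pb(OAc)4 then returns to the route at 18, at the price of a regiochemical competition between the two ortho carbons.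

Further compounds

F1 | step 13 | 2-(trimethylsilyl)ethyl (2E,4S,5E)-6-[(1R,6R,8S,8aR)-3-acetoxy-3,6,8-trimethyl-2,7-dioxo-1,2,3,5,6,7,8,8a-octahydronaphthalen-1-yl]-4-{[tert-butyl(dimethyl)silyl]oxymethyl}-4,5-dimethylhexa-2,5-dienoate (both C3 epimers) | O=C1C(C)(OC(C)=O)C=C2C[C@@H](C)C(=O)[C@@H](C)[C@@H]2[C@H]1/C=C(\C)[C@](C)(/C=C/C(=O)OCC[Si](C)(C)C)CO[Si](C)(C)C(C)(C)C
F2 | step 14 | 2-(trimethylsilyl)ethyl (2E,4S,5E)-4-{[tert-butyl(dimethyl)silyl]oxymethyl}-4,5-dimethyl-6-[(1S,6S,8R,8aS)-3,6,8-trimethyl-2,7-dioxo-1,2,3,5,6,7,8,8a-octahydronaphthalen-1-yl]hexa-2,5-dienoate (both C3 epimers) | O=C1C(C)C=C2C[C@H](C)C(=O)[C@H](C)[C@H]2[C@@H]1/C=C(\C)[C@](C)(/C=C/C(=O)OCC[Si](C)(C)C)CO[Si](C)(C)C(C)(C)C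
F3 | step 12 | 2-(trimethylsilyl)ethyl (2E,4S,5E)-4-{[tert-butyl(dimethyl)silyl]oxymethyl}-6-[2-hydroxy-3-methyl-5-(2-methyl-3-oxopentyl)phenyl]-4,5-dimethylhexa-2,5-dienoate (epimers at C2 of the oxopentyl chain) | CCC(=O)C(C)Cc1cc(C)c(O)c(/C=C(\C)[C@](C)(/C=C/C(=O)OCC[Si](C)(C)C)CO[Si](C)(C)C(C)(C)C)c1
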